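**Assumption:** the target has no stereocentre and no hindered biaryl axis, so it is achiral and no stereocontrol is needed. Ring A is the ring that keeps a prenyl group; ring B is the ring that keeps the free hydroxyl.

## Retrosynthetic overview

1. Both benzene rings are bought: 4-bromophenol 1 and prenyl bromide 2 give bromodiprenylphenol 3; 4-bromocatechol 4 and 2 give bromoprenylcatechol 5 (disconnection: ortho-C-prenylation of a sodium phenoxide).
2. Biaryl disconnection: 3 (through bis(pinacolato)diboron 6 and boronate 7) plus 5 give the open, unprotected triprenyl biaryl triol 8 (Suzuki–Miyaura).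
3. Key disconnection: both pyran O–CMe2 bonds of target 13 are cut at once back to 8. In the forward direction one charge of DDQ closes both pyrans in the same flask, with no protecting group.
4. Ring order: the pyran on catechol ring B closes first (via 9, 10, 11), then the pyran on ring A (via 12). Each closure is an ortho-quinone methide oxa-6π electrocyclisation, as in the presumed natural cyclisation of prenylated phenols.

## Route

Step 1
Reactants: 1 4-bromophenol; 2 prenyl bromide (1-bromo-3-methylbut-2-ene)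
Product: 3 4-bromo-2,6-bis(3-methylbut-2-en-1-yl)phenol
Conditions: NaH (2.3 equiv), PhMe, 0 °C; then 2 (2.3 equiv), 0 → 23 °C, 16 h
Reagents that add atoms: 2 prenyl bromide, CC(C)=CCBr
Why: A sodium phenoxide in a non-polar solvent reacts as a tight ion pair that delivers the allylic bromide to the ortho carbon (phenoxide ortho-C-alkylation), and with the para position blocked by bromine and excess base present the second ortho position is prenylated in the same pot; no stereocentre is formed.

Step 2
Reactants: 4 4-bromobenzene-1,2-diol; 2 prenyl bromide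
Product: 5 5-bromo-3-(3-methylbut-2-en-1-yl)benzene-1,2-diol
Conditions: NaH (1.05 equiv), PhMe–Et2O (4:1), 0 °C; then 2 (1.0 equiv), 0 → 23 °C
Reagents that add atoms: 2 prenyl bromide, CC(C)=CCBr
Why: The same phenoxide ortho-C-alkylation applies; of the two ortho carbons the one wedged between oxygen and bromine is shielded, so prenylation should go to the open ortho carbon next to the hydroxyl that is para to bromine; no stereocentre is formed.

Step 3
Reactants: 3 4-bromo-2,6-bis(3-methylbut-2-en-1-yl)phenol; 5 5-bromo-3-(3-methylbut-2-en-1-yl)benzene-1,2-diol; 6 bis(pinacolato)diboron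
Product: 8 5-[4-hydroxy-3,5-bis(3-methylbut-2-en-1-yl)phenyl]-3-(3-methylbut-2-en-1-yl)benzene-1,2-diol, via aryl pinacol boronate 7 (not isolated)
Conditions: 6 (1.1 equiv), Pd(dppf)Cl2 (5 mol %), KOAc (3 equiv), 1,4-dioxane, 90 °C; then 5 (0.9 equiv), degassed 2 M aq K3PO4 (4 equiv), 90 °C, Ar; dilute HCl work-up
Reagents that add atoms: bis(pinacolato)diboron 6, CC1(C)OB(OC1(C)C)B1OC(C)(C)C(C)(C)O1 (its boryl group enters 7 only and none of it remains in 8)
Why: Miyaura borylation of the electron-rich bromide 3 followed in the same flask by Suzuki–Miyaura coupling with bromide 5 tolerates free phenols when oxygen is excluded, and the biaryl has no ortho substituents, so no chiral axis or stereocentre arises.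

Step 4
Reactants: 8 5-[4-hydroxy-3,5-bis(3-methylbut-2-en-1-yl)phenyl]-3-(3-methylbut-2-en-1-yl)benzene-1,2-diol
Product: 13 2,2-dimethyl-6-[2,2-dimethyl-8-(3-methylbut-2-en-1-yl)-2H-chromen-6-yl]-2H-chromen-8-ol, via ortho-quinone 9 (not isolated), via hydroxy ortho-quinone methide 10 (not isolated), via mono-chromene 11 (not isolated), via ring A ortho-quinone methide 12 (not isolated)
Conditions: DDQ (2.1 equiv), 1,4-dioxane, 23 °C, 1 h, then 80 °C, 3 h
Reagents that add atoms: none
Why: Proposed new method: DDQ first oxidises the catechol ring to ortho-quinone 9, whose benzylic and allylic CH2 lets it tautomerise to hydroxy ortho-quinone methide 10, which closes by oxa-6π electrocyclisation to 11, and the second equivalent dehydrogenates the diprenylphenol ring to ortho-quinone methide 12, which closes in the same way to 13 (the single ring A oxygen can engage only one of its two prenyl groups); the closest known reaction types are the DDQ oxidative cyclisation of ortho-prenylphenols to 2,2-dimethyl-2H-chromenes and the isomerisation of prenylquinones to chromenols; no stereocentre is formed.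

## Compound list

1 | 4-bromophenol | Oc1ccc(Br)cc1 | starting material
2 | prenyl bromide (1-bromo-3-methylbut-2-ene) | CC(C)=CCBr | starting material
3 | 4-bromo-2,6-bis(3-methylbut-2-en-1-yl)phenol | CC(C)=CCc1cc(Br)cc(CC=C(C)C)c1O | intermediate
4 | 4-bromobenzene-1,2-diol (4-bromocatechol) | Oc1ccc(Br)cc1O | starting material
5 | 5-bromo-3-(3-methylbut-2-en-1-yl)benzene-1,2-diol | CC(C)=CCc1cc(Br)cc(O)c1O | intermediate
6 | bis(pinacolato)diboron | CC1(C)OB(OC1(C)C)B1OC(C)(C)C(C)(C)O1 | starting material
7 | 2,6-bis(3-methylbut-2-en-1-yl)-4-(4,4,5,5-tetramethyl-1,3,2-dioxaborolan-2-yl)phenol | CC(C)=CCc1cc(B2OC(C)(C)C(C)(C)O2)cc(CC=C(C)C)c1O | intermediate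
8 | 5-[4-hydroxy-3,5-bis(3-methylbut-2-en-1-yl)phenyl]-3-(3-methylbut-2-en-1-yl)benzene-1,2-diol | CC(C)=CCc1cc(-c2cc(O)c(O)c(CC=C(C)C)c2)cc(CC=C(C)C)c1O | intermediate
9 | 5-[4-hydroxy-3,5-bis(3-methylbut-2-en-1-yl)phenyl]-3-(3-methylbut-2-en-1-yl)cyclohexa-3,5-diene-1,2-dione | CC(C)=CCC1=CC(c2cc(CC=C(C)C)c(O)c(CC=C(C)C)c2)=CC(=O)C1=O | intermediate
10 | 2-hydroxy-4-[4-hydroxy-3,5-bis(3-methylbut-2-en-1-yl)phenyl]-6-(3-methylbut-2-en-1-ylidene)cyclohexa-2,4-dien-1-one (alkylidene geometry not fixed; it equilibrates) | CC(C)=CC=C1C=C(c2cc(CC=C(C)C)c(O)c(CC=C(C)C)c2)C=C(O)C1=O | intermediate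
11 | 6-[4-hydroxy-3,5-bis(3-methylbut-2-en-1-yl)phenyl]-2,2-dimethyl-2H-chromen-8-ol | CC(C)=CCc1cc(-c2cc(O)c3c(c2)C=CC(C)(C)O3)cc(CC=C(C)C)c1O | intermediate
12 | 4-(8-hydroxy-2,2-dimethyl-2H-chromen-6-yl)-2-(3-methylbut-2-en-1-yl)-6-(3-methylbut-2-en-1-ylidene)cyclohexa-2,4-dien-1-one (alkylidene geometry not fixed; it equilibrates) | CC(C)=CC=C1C=C(c2cc(O)c3c(c2)C=CC(C)(C)O3)C=C(CC=C(C)C)C1=O | intermediate
13 | 2,2-dimethyl-6-[2,2-dimethyl-8-(3-methylbut-2-en-1-yl)-2H-chromen-6-yl]-2H-chromen-8-ol | CC(C)=CCc1cc(-c2cc(O)c3c(c2)C=CC(C)(C)O3)cc2c1OC(C)(C)C=C2 | target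

## Step count and risks

Total steps: 4. Longest linear sequence: 3 (1 → 3 → 8 → 13, or 4 → 5 → 8 → 13).

The three steps most likely to fail:

**Step 4 (double oxidative cyclisation of the unprotected triol).** The catechol-derived ortho-quinone 9 may dimerise or add phenols faster than it tautomerises, and excess DDQ may attack the remaining prenyl group or the free phenol of 13. The fallback sets out from 8 and comes back at 13. The least hindered hydroxyl of 8 (the catechol hydroxyl that has an ortho hydrogen) is silylated with TBSCl (1.0 equiv) and imidazole in CH2Cl2 at 0 °C. This gives 4-[3-(tert-butyldimethylsilyloxy)-4-hydroxy-5-(3-methylbut-2-en-1-yl)phenyl]-2,6-bis(3-methylbut-2-en-1-yl)phenol F5. With the catechol masked, no ortho-quinone can form, and DDQ (2.1 equiv, 80 °C) closes both rings by the ordinary ortho-prenylphenol dehydrogenation. The product is tert-butyl{[2,2-dimethyl-6-(2,2-dimethyl-8-(3-methylbut-2-en-1-yl)-2H-chromen-6-yl)-2H-chromen-8-yl]oxy}dimethylsilane F6. TBAF in THF at 0 °C then frees 13.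

**Step 2 (site of prenylation on 4-bromocatechol).** Attack at the carbon between oxygen and bromine, para attack and O-alkylation can all erode the yield, and the regioisomers may be hard to separate. The fallback sets out from 2 and comes back at 5. Commercial 4-bromo-2-methoxyphenol F1 has only one free ortho position, so its sodium phenoxide (NaH, PhMe) reacts with 2 to give a single C-prenyl isomer, 4-bromo-2-methoxy-6-(3-methylbut-2-en-1-yl)phenol F2. Nucleophilic demethylation with NaSEt in DMF at 120 °C, which is basic and so does not cyclise the prenyl phenol to a chroman, then gives 5.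

**Step 3 (Suzuki coupling with a free catechol).** The catechol can bind boron or palladium and is air-sensitive in base, which may stall the coupling. The fallback sets out from 5 and comes back at 8. Compound 5 is converted with MOMCl and i-Pr2NEt into 5-bromo-1,2-bis(methoxymethoxy)-3-(3-methylbut-2-en-1-yl)benzene F3. F3 is coupled with boronate 7, made from 3 as in step 3 and now isolated, using Pd(PPh3)4 and aq K2CO3 in DME at 85 °C. This gives 4-[3,4-bis(methoxymethoxy)-5-(3-methylbut-2-en-1-yl)phenyl]-2,6-bis(3-methylbut-2-en-1-yl)phenol F4. Brief treatment with dilute HCl in MeOH at 23 °C removes both acetals and gives 8.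

## Further compounds

F1 | step 2 | 4-bromo-2-methoxyphenol | COc1cc(Br)ccc1O
F2 | step 2 | 4-bromo-2-methoxy-6-(3-methylbut-2-en-1-yl)phenol | COc1cc(Br)cc(CC=C(C)C)c1O
F3 | step 3 | 5-bromo-1,2-bis(methoxymethoxy)-3-(3-methylbut-2-en-1-yl)benzene | COCOc1cc(Br)cc(CC=C(C)C)c1OCOC
F4 | step 3 | 4-[3,4-bis(methoxymethoxy)-5-(3-methylbut-2-en-1-yl)phenyl]-2,6-bis(3-methylbut-2-en-1-yl)phenol | COCOc1cc(-c2cc(CC=C(C)C)c(O)c(CC=C(C)C)c2)cc(CC=C(C)C)c1OCOC
F5 | step 4 | 4-[3-(tert-butyldimethylsilyloxy)-4-hydroxy-5-(3-methylbut-2-en-1-yl)phenyl]-2,6-bis(3-methylbut-2-en-1-yl)phenol | CC(C)=CCc1cc(-c2cc(O[Si](C)(C)C(C)(C)C)c(O)c(CC=C(C)C)c2)cc(CC=C(C)C)c1O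
F6 | step 4 | tert-butyl{[2,2-dimethyl-6-(2,2-dimethyl-8-(3-methylbut-2-en-1-yl)-2H-chromen-6-yl)-2H-chromen-8-yl]oxy}dimethylsilane | CC(C)=CCc1cc(-c2cc(O[Si](C)(C)C(C)(C)C)c3c(c2)C=CC(C)(C)O3)cc2c1OC(C)(C)C=C2
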